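Ring A (cyclopentane C1–C5) bears oxygen at C1 beside the spiro atom C5, and C5 is bonded to C6 of ring B (C5–C10): a latent 2-acetylcyclopentanone. This β-diketone, with the C3 isopropenyl stereocentre in place, is an isomer of (R)-carvone oxide. Everything rests on a Lewis acid 1,2-acyl shift that contracts the carvone six-membered ring to ring A and, in the same operation, extrudes C6–C7 as an acetyl group on the future spiro carbon. The precursor is simply the epoxy ketone of carvone. Crotonaldehyde then closes ring B on this carbon; methyl addition, directed reduction, acylation, oxidative transposition and α'-acetoxylation complete the target.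

Key step: step 2

Remark: labels C1–C10 follow the spiro[4.5]decane numbering of the target (C1 senecioyloxy, C3 isopropenyl, C5 spiro, C6 vinylic methyl, C8 ketone, C9 acetoxy, C10 methyl). Compound 3 is assumed to react through its enol, so its C2 configuration does not matter.

Step 1
Reactants: 1 (R)-(−)-carvone
Product: 2 (1R,4R,6R)-1-methyl-4-(prop-1-en-2-yl)-7-oxabicyclo[4.1.0]heptan-2-one (epoxide trans to the isopropenyl group)
Conditions: 35% aq. H2O2, NaOH (cat.), MeOH, 0 °C
Reagents that add atoms: hydrogen peroxide, OO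
Why: Weitz–Scheffer nucleophilic epoxidation touches only the electron-poor enone alkene, and hydroperoxide adds axially to the β-carbon anti to the equatorial isopropenyl group, which sets both epoxide carbons trans to it.

Step 2
Reactants: 2 (1R,4R,6R)-1-methyl-4-(prop-1-en-2-yl)-7-oxabicyclo[4.1.0]heptan-2-one
Product: 3 (4R)-2-acetyl-4-(prop-1-en-2-yl)cyclopentan-1-one (C2 epimers and enol forms)
Conditions: BF3·OEt2 (0.3 equiv), CH2Cl2, −40 to 0 °C; then H2O
Reagents that add atoms: none
Why: BF3 binds the epoxide oxygen, the C6–O bond (β to the carbonyl) lengthens because a cation α to the carbonyl is disfavoured, and the acyl carbon C2 of 2 shifts from C1 to C6 at the rear of the breaking bond while C1–O collapses to the acetyl carbonyl. The closest known reaction type is the Lewis acid rearrangement of 2,3-epoxycyclohexanones to 2-acylcyclopentanones, a semipinacol-type 1,2-acyl shift as known for isophorone oxide. Ring A is closed not by an exo or endo cyclisation but by this suprafacial 1,2-shift through a three-centre transition state, taking the six-membered ring to a five-membered one. The only new stereocentre, C2 of 3, forms with inversion but lies between two carbonyls and equilibrates through the enol, so it needs no control, while C4 comes unchanged from carvone. The step needs acyl over methyl migration and activation of the epoxide without attack on the isopropenyl alkene. The higher migratory aptitude of acyl in this manifold, the ring geometry that holds C2 behind the C6–O bond, and aprotic low-temperature conditions with substoichiometric Lewis acid should secure this.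

Step 3
Reactants: 3 (4R)-2-acetyl-4-(prop-1-en-2-yl)cyclopentan-1-one; 4 (E)-but-2-enal (crotonaldehyde)
Product: 6 (3R,5R,10S)-10-methyl-3-(prop-1-en-2-yl)spiro[4.5]dec-7-ene-1,6-dione, via Michael adduct keto-aldehyde 5 (not isolated)
Conditions: (R)-α,α-diphenylprolinol trimethylsilyl ether (10 mol%), PhCO2H (10 mol%), toluene, 0 °C to rt; then p-TsOH·H2O (20 mol%), 60 °C
Reagents that add atoms: none
Why: This is an iminium-catalysed Michael addition followed by acid-catalysed intramolecular aldol condensation (Robinson-type spiroannulation), in which the silyloxydiphenylmethyl group of the (R)-catalyst shields one face of the (E)-iminium ion and fixes C10, the enol of 3 is attacked anti to the C3 isopropenyl group and fixes C5, and only the acetyl methyl (future C7) gives a ketol that can dehydrate, since closure from C2 would need a bridgehead alkene.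

Step 4
Reactants: 6 (3R,5R,10S)-10-methyl-3-(prop-1-en-2-yl)spiro[4.5]dec-7-ene-1,6-dione
Product: 8 (3R,5S,6R,10S)-6-hydroxy-6,10-dimethyl-3-(prop-1-en-2-yl)spiro[4.5]dec-7-en-1-one, via lithium enolate 7 (not isolated)
Conditions: LiN(i-Pr)2 (LDA, 1.05 equiv), THF, −78 °C; MeLi (1.3 equiv), −78 °C; AcOH quench at −78 °C
Reagents that add atoms: methyllithium, [Li]C
Why: Kinetic deprotonation at C2 masks the C1 ketone as its lithium enolate (in situ protection), so methyllithium adds 1,2 only to the C6 enone carbonyl, from the ring B face of C4H2 opposite to the pseudoaxial C1 branch, which places the C6 hydroxyl cis to C1 (this centre is erased in step 7, so its epimer would converge).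

Step 5
Reactants: 8 (3R,5S,6R,10S)-6-hydroxy-6,10-dimethyl-3-(prop-1-en-2-yl)spiro[4.5]dec-7-en-1-one
Product: 9 (1S,3R,5R,6R,10S)-6,10-dimethyl-3-(prop-1-en-2-yl)spiro[4.5]dec-7-ene-1,6-diol
Conditions: Me4NBH(OAc)3, MeCN/AcOH, −25 °C; then H2O
Reagents that add atoms: none
Why: In this Evans–Saksena hydroxyl-directed reduction the C6 hydroxyl exchanges onto boron and delivers hydride intramolecularly to the face of the C1 carbonyl that looks towards C6, so the new C1 hydroxyl ends cis to C10 and trans to the isopropenyl group (1S).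

Step 6
Reactants: 9 (1S,3R,5R,6R,10S)-6,10-dimethyl-3-(prop-1-en-2-yl)spiro[4.5]dec-7-ene-1,6-diol; 10 3-methylbut-2-enoyl chloride (senecioyl chloride)
Product: 11 (1S,3R,5R,6R,10S)-6-hydroxy-6,10-dimethyl-3-(prop-1-en-2-yl)spiro[4.5]dec-7-en-1-yl 3-methylbut-2-enoate
Conditions: pyridine, DMAP (cat.), CH2Cl2, 0 °C to rt
Reagents that add atoms: none
Why: DMAP-catalysed acylation distinguishes the secondary C1 alcohol from the tertiary allylic C6 alcohol, pyridine in place of a trialkylamine avoids vinylketene formation and deconjugation of the senecioyl unit, and no stereocentre is touched.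

Step 7
Reactants: 11 (1S,3R,5R,6R,10S)-6-hydroxy-6,10-dimethyl-3-(prop-1-en-2-yl)spiro[4.5]dec-7-en-1-yl 3-methylbut-2-enoate
Product: 12 (1S,3R,5S,10S)-6,10-dimethyl-8-oxo-3-(prop-1-en-2-yl)spiro[4.5]dec-6-en-1-yl 3-methylbut-2-enoate
Conditions: [C5H5NH][CrO3Cl] (pyridinium chlorochromate), 4 Å molecular sieves, CH2Cl2, rt
Reagents that add atoms: pyridinium chlorochromate (delivers the C8 oxygen), [O-][Cr](=O)(=O)Cl.c1cc[nH+]cc1
Why: In this Babler–Dauben oxidative transposition the tertiary allylic chromate ester undergoes a [3,3]-sigmatropic shift that places a chromate oxygen on C8 and is then oxidised to the enone, which creates the C6=C7 bond and removes the auxiliary C6 stereocentre.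

Step 8
Reactants: 12 (1S,3R,5S,10S)-6,10-dimethyl-8-oxo-3-(prop-1-en-2-yl)spiro[4.5]dec-6-en-1-yl 3-methylbut-2-enoate
Product: 13 (1S,3R,5S,9S,10R)-9-acetoxy-6,10-dimethyl-8-oxo-3-(prop-1-en-2-yl)spiro[4.5]dec-6-en-1-yl 3-methylbut-2-enoate (target)
Conditions: Mn(OAc)3·2H2O, benzene, reflux (Dean–Stark)
Reagents that add atoms: manganese triacetate dihydrate (delivers OAc), CC(=O)[O-].CC(=O)[O-].CC(=O)[O-].[Mn+3].O.O
Why: α'-Acetoxylation of an enone by Mn(OAc)3 proceeds through the manganese enolate at C9, the only enolisable α' position, where acetate is transferred to the face opposite to the adjacent C10 methyl group and the epimerisable centre settles in the trans-diequatorial (9S) arrangement.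

Compound list
1 | (R)-(−)-carvone, (5R)-2-methyl-5-(prop-1-en-2-yl)cyclohex-2-en-1-one | C=C(C)[C@H]1CC(=O)C(C)=CC1 | starting material
2 | (1R,4R,6R)-1-methyl-4-(prop-1-en-2-yl)-7-oxabicyclo[4.1.0]heptan-2-one | C=C(C)[C@H]1CC(=O)[C@]2(C)O[C@@H]2C1 | intermediate
3 | (4R)-2-acetyl-4-(prop-1-en-2-yl)cyclopentan-1-one (C2 epimers and enol forms) | C=C(C)[C@H]1CC(=O)C(C(C)=O)C1 | intermediate
4 | (E)-but-2-enal (crotonaldehyde) | C/C=C/C=O | starting material
5 | (3S)-3-[(1S,4R)-1-acetyl-2-oxo-4-(prop-1-en-2-yl)cyclopentyl]butanal | C=C(C)[C@H]1CC(=O)[C@](C1)(C(C)=O)[C@@H](C)CC=O | intermediate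
6 | (3R,5R,10S)-10-methyl-3-(prop-1-en-2-yl)spiro[4.5]dec-7-ene-1,6-dione | C=C(C)[C@H]1CC(=O)[C@]2(C1)C(=O)C=CC[C@@H]2C | intermediate
7 | lithium C1=C2 enolate of 6 | [Li+].C=C(C)[C@H]1C=C([O-])[C@]2(C1)C(=O)C=CC[C@@H]2C | intermediate
8 | (3R,5S,6R,10S)-6-hydroxy-6,10-dimethyl-3-(prop-1-en-2-yl)spiro[4.5]dec-7-en-1-one | C=C(C)[C@H]1CC(=O)[C@]2(C1)[C@](C)(O)C=CC[C@@H]2C | intermediate
9 | (1S,3R,5R,6R,10S)-6,10-dimethyl-3-(prop-1-en-2-yl)spiro[4.5]dec-7-ene-1,6-diol | C=C(C)[C@H]1C[C@H](O)[C@]2(C1)[C@](C)(O)C=CC[C@@H]2C | intermediate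
10 | 3-methylbut-2-enoyl chloride (senecioyl chloride) | CC(C)=CC(=O)Cl | starting material
11 | (1S,3R,5R,6R,10S)-6-hydroxy-6,10-dimethyl-3-(prop-1-en-2-yl)spiro[4.5]dec-7-en-1-yl 3-methylbut-2-enoate | C=C(C)[C@H]1C[C@H](OC(=O)C=C(C)C)[C@]2(C1)[C@](C)(O)C=CC[C@@H]2C | intermediate
12 | (1S,3R,5S,10S)-6,10-dimethyl-8-oxo-3-(prop-1-en-2-yl)spiro[4.5]dec-6-en-1-yl 3-methylbut-2-enoate | C=C(C)[C@H]1C[C@H](OC(=O)C=C(C)C)[C@]2(C1)C(C)=CC(=O)C[C@@H]2C | intermediate
13 | (1S,3R,5S,9S,10R)-9-acetoxy-6,10-dimethyl-8-oxo-3-(prop-1-en-2-yl)spiro[4.5]dec-6-en-1-yl 3-methylbut-2-enoate | C=C(C)[C@H]1C[C@H](OC(=O)C=C(C)C)[C@]2(C1)C(C)=CC(=O)[C@@H](OC(C)=O)[C@@H]2C | target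

Total step count: 8. Longest linear sequence: 8 steps (1 to 13).

Steps most likely to fail

Step 2 (key step). What may go wrong:
- methyl migration in place of acyl migration;
- proton loss to an allylic ketol;
- capture of the developing positive charge by the isopropenyl alkene;
- sequestration of the Lewis acid by the enolised product.

The fallback sets out from 2 and comes back at 3, and it keeps the six-to-five contraction but separates ionisation from epoxide activation. Acid-catalysed hydrolysis (HClO4 cat., THF/H2O) opens the epoxide at the β-carbon with inversion. This gives the trans-diol (2R,3S,5R)-2,3-dihydroxy-2-methyl-5-(prop-1-en-2-yl)cyclohexan-1-one F1. Selective mesylation of the secondary hydroxyl (MsCl, Et3N, CH2Cl2, 0 °C) gives (1S,2R,5R)-2-hydroxy-2-methyl-3-oxo-5-(prop-1-en-2-yl)cyclohexyl methanesulfonate F2. In the chair of F2 the mesylate and the isopropenyl group are both equatorial, so the C–OMs bond is antiperiplanar to the ring bond to the acyl carbon. Et3Al (CH2Cl2, −78 °C) forms the aluminium alkoxide and triggers a stereoelectronically aligned semipinacol 1,2-acyl shift to 3.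

Step 3. What may go wrong: poor facial selectivity at the enol carbon if catalyst control at C10 and substrate control at C5 are mismatched, and slow formation of the quaternary centre. The fallback sets out from 3 and comes back at 5.
- An iridium-catalysed branched-selective allylic alkylation of 3 with (E)-but-2-enyl methyl carbonate ([Ir(cod)Cl]2, chiral phosphoramidite ligand, base, THF) forms the vicinal quaternary and tertiary centres under ligand control. It gives (2S,4R)-2-acetyl-2-[(2S)-but-3-en-2-yl]-4-(prop-1-en-2-yl)cyclopentan-1-one F3.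
- An aldehyde-selective Wacker oxidation (PdCl2(PhCN)2, CuCl2·2H2O, AgNO2, O2, t-BuOH/MeNO2) reacts at the monosubstituted vinyl group and leaves the 1,1-disubstituted isopropenyl group. It gives 5, which is closed to 6 with p-TsOH as in step 3.

Step 4. What may go wrong: proton exchange between the enolate and unreacted ketone, leading to attack of methyllithium at C1, or retro-aldol cleavage of the C5–C6 bond during the quench. The fallback sets out from 6 and comes back at 8, and it replaces enolate masking by a temporary change of oxidation level.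
- NaBH4 in MeOH/CH2Cl2 at −78 °C reduces the saturated C1 ketone in preference to the enone. It gives (3R,5R,10S)-1-hydroxy-10-methyl-3-(prop-1-en-2-yl)spiro[4.5]dec-7-en-6-one F4, in which the C1 configuration is irrelevant.
- Excess MeLi adds to C6 of the alkoxide to give (3R,5R,6R,10S)-6,10-dimethyl-3-(prop-1-en-2-yl)spiro[4.5]dec-7-ene-1,6-diol F5 as C1 epimers.
- Buffered Dess–Martin periodinane oxidises only the secondary alcohol and returns 8.

Further compounds
F1 | step 2 | (2R,3S,5R)-2,3-dihydroxy-2-methyl-5-(prop-1-en-2-yl)cyclohexan-1-one | C=C(C)[C@H]1CC(=O)[C@](C)(O)[C@@H](O)C1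
F2 | step 2 | (1S,2R,5R)-2-hydroxy-2-methyl-3-oxo-5-(prop-1-en-2-yl)cyclohexyl methanesulfonate | C=C(C)[C@H]1CC(=O)[C@](C)(O)[C@@H](OS(C)(=O)=O)C1
F3 | step 3 | (2S,4R)-2-acetyl-2-[(2S)-but-3-en-2-yl]-4-(prop-1-en-2-yl)cyclopentan-1-one | C=C(C)[C@H]1CC(=O)[C@](C1)(C(C)=O)[C@@H](C)C=C
F4 | step 4 | (3R,5R,10S)-1-hydroxy-10-methyl-3-(prop-1-en-2-yl)spiro[4.5]dec-7-en-6-one (C1 epimers) | C=C(C)[C@H]1CC(O)[C@]2(C1)C(=O)C=CC[C@@H]2C
F5 | step 4 | (3R,5R,6R,10S)-6,10-dimethyl-3-(prop-1-en-2-yl)spiro[4.5]dec-7-ene-1,6-diol (C1 epimers) | C=C(C)[C@H]1CC(O)[C@]2(C1)[C@](C)(O)C=CC[C@@H]2C
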